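## Retrosynthetic overview

1. The target comes from its allyl ester. The Z methyl enoate is cut by a Still–Gennari olefination into 3-(furan-3-yl)propanal and a trifluoroethyl phosphonoacetate, itself attached to the C9 ethyl arm by alkylation with a primary iodide.
2. The E enoic acid arm is cut by a Horner–Wadsworth–Emmons (HWE) olefination with a homoprenyl-substituted allyl phosphonoacetate. The 6E trisubstituted alkene is cut by a Johnson–Claisen rearrangement of an isopropenyl carbinol.
3. Both arms grow from (S)-4-isopropenyl-δ-valerolactone: the acyl side becomes the carbinol/Claisen arm, the alkoxy side becomes the iodide.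
4. Key step: the single stereocentre is set while the lactone C–O bond is closed, by enantioselective oxidative desymmetrisation of prochiral 3-isopropenylpentane-1,5-diol (made from diethyl glutaconate, isopropenylmagnesium bromide and LiAlH4).
5. Rings: the furan is carried in intact from 3-bromofuran. The δ-lactone is the only ring made (step 3) and is opened again in step 4.

Assumption: the target is taken exactly as drawn (9S; 2E,6E in the acid arm; Z in the ester arm). The iridium catalyst for step 3 is used as the enantiomer that delivers the (S)-lactone.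

## Route

Step 1
Reactants: 1 diethyl glutaconate; 2 isopropenylmagnesium bromide
Product: 4 diethyl 3-(prop-1-en-2-yl)pentanedioate, via silyl ketene acetal 3 (not isolated)
Conditions: 2 (1.4 equiv), CuBr·SMe2 (10 mol %), Me3SiCl (2.5 equiv), THF, −78 → −30 °C; then 1 M HCl, 0 °C
Reagents that add atoms: none
Why: Conjugate (1,4-) addition of a Grignard reagent catalysed by monovalent copper and accelerated by Me3SiCl so that it outruns γ-deprotonation of the glutaconate; the enolate is trapped as 3 and hydrolysed on work-up to the prochiral diester.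

Step 2
Reactants: 4 diethyl 3-(prop-1-en-2-yl)pentanedioate
Product: 5 3-(prop-1-en-2-yl)pentane-1,5-diol
Conditions: LiAlH4 (1.5 equiv), THF, 0 °C → rt; Fieser work-up
Reagents that add atoms: none
Why: Hydride reduction of both esters; the isolated 1,1-disubstituted alkene is inert to LiAlH4, and the product is a prochiral diol with two enantiotopic CH2CH2OH arms.

Step 3
Reactants: 5 3-(prop-1-en-2-yl)pentane-1,5-diol
Product: 8 (4S)-4-(prop-1-en-2-yl)oxan-2-one, via hydroxy aldehyde 6 (not isolated), via lactol 7 (not isolated)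
Conditions: Cp*Ir[trans-TsNCH(Ph)CH(Ph)NH] (2 mol %) as the single enantiomer that leads to (4S)-8, acetone/i-PrOH 9:1, 30 °C, 24–48 h
Reagents that add atoms: none
Why: Proposed new method: a redox-dynamic oxidative desymmetrising lactonisation in which the 16-electron trivalent iridium amido complex dehydrogenates one CH2OH of 5 by concerted outer-sphere hydride/proton transfer (acetone accepts the hydrogen), hydroxy aldehyde 6 closes to lactol 7 (this forms the ring C–O bond) and 7 is dehydrogenated to 8; because the Ir–H/i-PrOH couple reduces the aldehyde back quickly while the lactol-to-lactone step is irreversible, the two lactol enantiomers equilibrate through prochiral 5 (Curtin–Hammett) and the stereocentre is fixed in the lactol dehydrogenation, where the chiral sulfonyldiamine pocket reads the anomeric carbinol (ring-O flank versus ring-CH2 flank) of the diequatorial chair (axial anomeric C–H antiperiplanar to a ring-oxygen lone pair, isopropenyl equatorial), so selecting the carbinol configuration fixes C4 as S; the closest known chemistry is the Noyori-type oxidative kinetic resolution of secondary alcohols in acetone and the Ir/Ru-catalysed Oppenauer-type oxidative lactonisation of cyclic meso-diols, neither shown for an acyclic 3-substituted pentane-1,5-diol nor run as a dynamic process.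

Step 4
Reactants: 8 (4S)-4-(prop-1-en-2-yl)oxan-2-one; 2 isopropenylmagnesium bromide
Product: 11 (3RS,5S)-5-(2-hydroxyethyl)-2,6-dimethylhepta-1,6-dien-3-ol, via aluminium lactolate 9 (not isolated), via aluminium alkoxy aldehyde 10 (not isolated)
Conditions: i-Bu2AlH (1.1 equiv), CH2Cl2, −78 °C; then 2 (2.5 equiv, THF), −78 → 0 °C; aq NH4Cl/potassium sodium tartrate
Reagents that add atoms: none
Why: Half-reduction of the lactone stops at the tetrahedral diisobutylaluminium lactolate 9, which is stable at −78 °C and, on warming with the Grignard reagent, opens to the aluminium alkoxide aldehyde 10 that takes up isopropenylmagnesium bromide by 1,2-addition before any free lactol is released; the new carbinol centre forms unselectively and is erased in step 6, while C5 is not touched.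

Step 5
Reactants: 11 (3RS,5S)-5-(2-hydroxyethyl)-2,6-dimethylhepta-1,6-dien-3-ol
Product: 12 (3RS,5R)-5-(2-iodoethyl)-2,6-dimethylhepta-1,6-dien-3-ol
Conditions: PPh3 (1.1 equiv), I2 (1.1 equiv), imidazole (1.5 equiv), CH2Cl2, −20 → 0 °C; used at once
Reagents that add atoms: iodine, [I][I]
Why: Appel-type (Garegg–Samuelsson) iodination, in which the unhindered primary alcohol forms the alkoxyphosphonium ion far faster than the hindered secondary allylic one; the descriptor at C5 becomes R only because iodine raises the CIP rank of that arm.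

Step 6
Reactants: 12 (3RS,5R)-5-(2-iodoethyl)-2,6-dimethylhepta-1,6-dien-3-ol; 13 triethyl orthoacetate
Product: 16 ethyl (4E,7R)-7-(2-iodoethyl)-4,8-dimethylnona-4,8-dienoate, via mixed orthoester 14 (not isolated), via ketene acetal 15 (not isolated)
Conditions: 13 (8 equiv), EtCO2H (10 mol %), 60 °C (30 min) then 135 °C (2 h), EtOH distilled off
Reagents that add atoms: none
Why: Johnson–Claisen orthoester rearrangement through a chair transition state with the carbinol substituent equatorial, which gives the E trisubstituted alkene (≥ 95:5 expected); orthoester exchange at 60 °C masks the hydroxyl before the iodide is heated.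

Step 7
Reactants: 17 prop-2-en-1-yl 2-(diethoxyphosphoryl)acetate; 18 5-bromo-2-methylpent-2-ene
Product: 19 prop-2-en-1-yl 2-(diethoxyphosphoryl)-6-methylhept-5-enoate
Conditions: NaH (1.05 equiv), DMF, 0 °C; then 18 (1.2 equiv), 60 °C
Reagents that add atoms: none
Why: SN2 C-alkylation of the sodium phosphonoacetate enolate by a primary bromide, with near 1:1 stoichiometry to limit dialkylation; the new centre is racemic and is lost in step 8.

Step 8
Reactants: 16 ethyl (4E,7R)-7-(2-iodoethyl)-4,8-dimethylnona-4,8-dienoate; 19 prop-2-en-1-yl 2-(diethoxyphosphoryl)-6-methylhept-5-enoate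
Product: 21 prop-2-en-1-yl (2E,6E,9R)-9-(2-iodoethyl)-6,10-dimethyl-2-(4-methylpent-3-en-1-yl)undeca-2,6,10-trienoate, via aldehyde 20 (not isolated)
Conditions: i-Bu2AlH (1.05 equiv), CH2Cl2, −78 °C; then lithium salt of 19 [19 (1.3 equiv), LiN(SiMe3)2 (1.25 equiv), THF], −78 °C → rt
Reagents that add atoms: none
Why: One-pot ester half-reduction and HWE olefination; with a lithium counter-ion at room temperature the addition is reversible, so the more stable E enoate (chain trans to the ester) dominates (about 10:1 expected, minor isomer removed by chromatography).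

Step 9
Reactants: 21 prop-2-en-1-yl (2E,6E,9R)-9-(2-iodoethyl)-6,10-dimethyl-2-(4-methylpent-3-en-1-yl)undeca-2,6,10-trienoate; 22 methyl 2-[bis(2,2,2-trifluoroethoxy)phosphoryl]acetate
Product: 23 prop-2-en-1-yl (2E,6E,9S)-9-{3-[bis(2,2,2-trifluoroethoxy)phosphoryl]-4-methoxy-4-oxobutyl}-6,10-dimethyl-2-(4-methylpent-3-en-1-yl)undeca-2,6,10-trienoate
Conditions: 22 (1.5 equiv), NaH (1.4 equiv), DMF, 0 °C; then 21, 45 °C
Reagents that add atoms: none
Why: SN2 C-alkylation of the Still–Gennari phosphonoacetate anion by the unhindered primary iodide, with excess nucleophile to suppress dialkylation; the phosphonate carbon is an epimer mixture (lost in step 12), and the descriptor at C9 returns to S by CIP ranking only.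

Step 10
Reactants: 24 3-bromofuran; 25 oxetane
Product: 27 3-(furan-3-yl)propan-1-ol, via 3-furyllithium 26 (not isolated)
Conditions: n-BuLi (1.05 equiv), THF, −78 °C; then 25 (1.2 equiv), BF3·OEt2 (1.2 equiv), −78 °C; aq NaHCO3
Reagents that add atoms: none
Why: Bromine–lithium exchange followed by BF3-promoted ring opening of oxetane by the aryllithium; holding −78 °C prevents isomerisation of 3-furyllithium to the 2-lithio isomer.

Step 11
Reactants: 27 3-(furan-3-yl)propan-1-ol
Product: 28 3-(furan-3-yl)propanal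
Conditions: Cu(MeCN)4OTf (5 mol %), 2,2′-bipyridine (5 mol %), TEMPO (5 mol %), N-methylimidazole (10 mol %), air, MeCN, rt
Reagents that add atoms: none
Why: Stahl-type aerobic alcohol oxidation with monovalent copper and a nitroxyl, which is selective for primary alcohols, stops at the aldehyde and leaves the furan untouched.

Step 12
Reactants: 23 prop-2-en-1-yl (2E,6E,9S)-9-{3-[bis(2,2,2-trifluoroethoxy)phosphoryl]-4-methoxy-4-oxobutyl}-6,10-dimethyl-2-(4-methylpent-3-en-1-yl)undeca-2,6,10-trienoate; 28 3-(furan-3-yl)propanal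
Product: 29 prop-2-en-1-yl (2E,6E,9S)-9-[(3Z)-6-(furan-3-yl)-3-(methoxycarbonyl)hex-3-en-1-yl]-6,10-dimethyl-2-(4-methylpent-3-en-1-yl)undeca-2,6,10-trienoate
Conditions: KN(SiMe3)2 (1.05 equiv), 18-crown-6 (3 equiv), THF, −78 °C; then 28 (1.3 equiv), −78 °C
Reagents that add atoms: none
Why: Still–Gennari HWE olefination, in which the electron-poor trifluoroethyl phosphonate with a dissociated potassium ion eliminates fast and irreversibly from the kinetic adduct to give the Z enoate (ester cis to the new chain, ≥ 10:1 expected); one equivalent of base deprotonates only the phosphonate.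

Step 13
Reactants: 29 prop-2-en-1-yl (2E,6E,9S)-9-[(3Z)-6-(furan-3-yl)-3-(methoxycarbonyl)hex-3-en-1-yl]-6,10-dimethyl-2-(4-methylpent-3-en-1-yl)undeca-2,6,10-trienoate
Product: 30 (2E,6E,9S)-9-[(3Z)-6-(furan-3-yl)-3-(methoxycarbonyl)hex-3-en-1-yl]-6,10-dimethyl-2-(4-methylpent-3-en-1-yl)undeca-2,6,10-trienoic acid
Conditions: Pd(PPh3)4 (5 mol %), morpholine (5 equiv), THF, rt; then aq citric acid
Reagents that add atoms: none
Why: Tsuji–Trost deallylation, in which zerovalent palladium ionises only the allyl ester to a π-allyl complex that morpholine captures; the methyl ester, the furan, the stereocentre and all alkene geometries are untouched.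

## Compound list

1 | diethyl (2E)-pent-2-enedioate (diethyl glutaconate) | CCOC(=O)/C=C/CC(=O)OCC | starting material
2 | prop-1-en-2-ylmagnesium bromide (isopropenylmagnesium bromide) | CC(=C)[Mg]Br | starting material
3 | ethyl 5-ethoxy-3-(prop-1-en-2-yl)-5-[(trimethylsilyl)oxy]pent-4-enoate (racemic silyl ketene acetal) | CCOC(=O)CC(C=C(OCC)O[Si](C)(C)C)C(C)=C | intermediate
4 | diethyl 3-(prop-1-en-2-yl)pentanedioate | CCOC(=O)CC(CC(=O)OCC)C(C)=C | intermediate
5 | 3-(prop-1-en-2-yl)pentane-1,5-diol | C=C(C)C(CCO)CCO | intermediate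
6 | (3S)-5-hydroxy-3-(prop-1-en-2-yl)pentanal | C=C(C)[C@H](CC=O)CCO | intermediate
7 | (4S)-4-(prop-1-en-2-yl)oxan-2-ol (anomer mixture) | C=C(C)[C@H]1CCOC(O)C1 | intermediate
8 | (4S)-4-(prop-1-en-2-yl)oxan-2-one | C=C(C)[C@H]1CCOC(=O)C1 | intermediate
9 | (4S)-2-{[bis(2-methylpropyl)alumanyl]oxy}-4-(prop-1-en-2-yl)oxane (diisobutylaluminium lactolate, anomer mixture) | C=C(C)[C@H]1CCOC(O[Al](CC(C)C)CC(C)C)C1 | intermediate
10 | (3S)-5-{[bis(2-methylpropyl)alumanyl]oxy}-3-(prop-1-en-2-yl)pentanal (ring-opened aluminium alkoxide of the lactolate) | C=C(C)[C@H](CC=O)CCO[Al](CC(C)C)CC(C)C | intermediate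
11 | (3RS,5S)-5-(2-hydroxyethyl)-2,6-dimethylhepta-1,6-dien-3-ol | C=C(C)[C@H](CC(O)C(C)=C)CCO | intermediate
12 | (3RS,5R)-5-(2-iodoethyl)-2,6-dimethylhepta-1,6-dien-3-ol | C=C(C)[C@H](CC(O)C(C)=C)CCI | intermediate
13 | triethyl orthoacetate (1,1,1-triethoxyethane) | CC(OCC)(OCC)OCC | starting material
14 | (3RS,5R)-3-(1,1-diethoxyethoxy)-5-(2-iodoethyl)-2,6-dimethylhepta-1,6-diene | C=C(C)[C@H](CC(OC(C)(OCC)OCC)C(C)=C)CCI | intermediate
15 | (3RS,5R)-3-[(1-ethoxyethenyl)oxy]-5-(2-iodoethyl)-2,6-dimethylhepta-1,6-diene | C=C(C)[C@H](CC(OC(=C)OCC)C(C)=C)CCI | intermediate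
16 | ethyl (4E,7R)-7-(2-iodoethyl)-4,8-dimethylnona-4,8-dienoate | C=C(C)[C@H](C/C=C(\C)CCC(=O)OCC)CCI | intermediate
17 | prop-2-en-1-yl 2-(diethoxyphosphoryl)acetate (allyl diethylphosphonoacetate) | C=CCOC(=O)CP(=O)(OCC)OCC | starting material
18 | 5-bromo-2-methylpent-2-ene | CC(C)=CCCBr | starting material
19 | prop-2-en-1-yl 2-(diethoxyphosphoryl)-6-methylhept-5-enoate (racemic) | C=CCOC(=O)C(CCC=C(C)C)P(=O)(OCC)OCC | intermediate
20 | (4E,7R)-7-(2-iodoethyl)-4,8-dimethylnona-4,8-dienal | C=C(C)[C@H](C/C=C(\C)CCC=O)CCI | intermediate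
21 | prop-2-en-1-yl (2E,6E,9R)-9-(2-iodoethyl)-6,10-dimethyl-2-(4-methylpent-3-en-1-yl)undeca-2,6,10-trienoate | C=C(C)[C@H](C/C=C(\C)CC/C=C(\CCC=C(C)C)C(=O)OCC=C)CCI | intermediate
22 | methyl 2-[bis(2,2,2-trifluoroethoxy)phosphoryl]acetate | COC(=O)CP(=O)(OCC(F)(F)F)OCC(F)(F)F | starting material
23 | prop-2-en-1-yl (2E,6E,9S)-9-{3-[bis(2,2,2-trifluoroethoxy)phosphoryl]-4-methoxy-4-oxobutyl}-6,10-dimethyl-2-(4-methylpent-3-en-1-yl)undeca-2,6,10-trienoate (epimer mixture at the phosphonate carbon) | C=C(C)[C@H](C/C=C(\C)CC/C=C(\CCC=C(C)C)C(=O)OCC=C)CCC(C(=O)OC)P(=O)(OCC(F)(F)F)OCC(F)(F)F | intermediate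
24 | 3-bromofuran | Brc1ccoc1 | starting material
25 | oxetane | C1COC1 | starting material
26 | furan-3-yllithium | [Li]c1ccoc1 | intermediate
27 | 3-(furan-3-yl)propan-1-ol | OCCCc1ccoc1 | intermediate
28 | 3-(furan-3-yl)propanal | O=CCCc1ccoc1 | intermediate
29 | prop-2-en-1-yl (2E,6E,9S)-9-[(3Z)-6-(furan-3-yl)-3-(methoxycarbonyl)hex-3-en-1-yl]-6,10-dimethyl-2-(4-methylpent-3-en-1-yl)undeca-2,6,10-trienoate | C=C(C)[C@H](C/C=C(\C)CC/C=C(\CCC=C(C)C)C(=O)OCC=C)CC/C(=C/CCc1ccoc1)C(=O)OC | intermediate
30 | (2E,6E,9S)-9-[(3Z)-6-(furan-3-yl)-3-(methoxycarbonyl)hex-3-en-1-yl]-6,10-dimethyl-2-(4-methylpent-3-en-1-yl)undeca-2,6,10-trienoic acid (CNP0201108.2) | C=C(C)[C@H](C/C=C(\C)CC/C=C(\CCC=C(C)C)C(=O)O)CC/C(=C/CCc1ccoc1)C(=O)OC | target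

## Step count and risks

Total step count: 13. Longest linear sequence: 10 steps (steps 1–6, 8, 9, 12, 13).

**Step 3 (proposed new method).** The enantiomeric excess could be low if reduction of the aldehyde back to the diol is too slow to make the process dynamic, or if the catalyst discriminates poorly between the lactol enantiomers. Dehydrogenation of the primary alcohol may also be sluggish. The fallback uses known chemistry, sets out from 4 and returns at 8. Diester 4 is saponified (LiOH, THF/H2O) to 3-(prop-1-en-2-yl)pentanedioic acid F1. Ac2O at 80 °C closes it to 4-(prop-1-en-2-yl)oxane-2,6-dione F2. Cinchona-alkaloid-mediated desymmetrising methanolysis (MeOH, toluene, −55 °C, using whichever of quinidine or quinine delivers the R half-ester) gives (3R)-5-methoxy-5-oxo-3-(prop-1-en-2-yl)pentanoic acid F3. LiBH4 reduces the ester arm of its lithium carboxylate to (3S)-5-hydroxy-3-(prop-1-en-2-yl)pentanoic acid F4, which TsOH in toluene lactonises to 8.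

**Step 8 (one-pot reduction and E-selective HWE).** An α-branched phosphonate can give only modest E:Z ratios, and the one-pot half-reduction can over-reduce. The fallback sets out from 16 (with 18 for the reagent) and returns at 21. Ester 16 is reduced with i-Bu2AlH at −78 °C and aldehyde 20 is isolated. Separately, commercial prop-2-en-1-yl (triphenyl-λ5-phosphanylidene)acetate is C-alkylated with 18 (MeCN, reflux) to [6-methyl-1-oxo-1-(prop-2-en-1-yloxy)hept-5-en-2-yl]triphenylphosphonium bromide F5. Aqueous NaOH converts this to the ylide prop-2-en-1-yl 6-methyl-2-(triphenyl-λ5-phosphanylidene)hept-5-enoate F6. Salt-free Wittig olefination of 20 with F6 (toluene, 70 °C) gives 21 with the high E selectivity typical of α-alkyl stabilised ylides.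

**Step 9 (alkylation of the Still–Gennari phosphonoacetate).** The anion is weakly nucleophilic, so the reaction may be slow, and dialkylation or loss of trifluoroethoxide can compete. The fallback sets out from 21 and returns at 23. The far more nucleophilic sodium salt of trimethyl phosphonoacetate (NaH, DMF, 50 °C) is alkylated by 21 to give prop-2-en-1-yl (2E,6E,9S)-9-[3-(dimethoxyphosphoryl)-4-methoxy-4-oxobutyl]-6,10-dimethyl-2-(4-methylpent-3-en-1-yl)undeca-2,6,10-trienoate F7. Me3SiBr with pyridine (CH2Cl2, 0 °C) gives prop-2-en-1-yl (2E,6E,9S)-9-{3-[bis(trimethylsilyloxy)phosphoryl]-4-methoxy-4-oxobutyl}-6,10-dimethyl-2-(4-methylpent-3-en-1-yl)undeca-2,6,10-trienoate F8. (COCl)2 with catalytic DMF gives prop-2-en-1-yl (2E,6E,9S)-9-[3-(dichlorophosphoryl)-4-methoxy-4-oxobutyl]-6,10-dimethyl-2-(4-methylpent-3-en-1-yl)undeca-2,6,10-trienoate F9. CF3CH2OH with pyridine then gives 23.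

## Further compounds

F1 | step 3 | 3-(prop-1-en-2-yl)pentanedioic acid | C=C(C)C(CC(=O)O)CC(=O)O
F2 | step 3 | 4-(prop-1-en-2-yl)oxane-2,6-dione | C=C(C)C1CC(=O)OC(=O)C1
F3 | step 3 | (3R)-5-methoxy-5-oxo-3-(prop-1-en-2-yl)pentanoic acid | C=C(C)[C@H](CC(=O)O)CC(=O)OC
F4 | step 3 | (3S)-5-hydroxy-3-(prop-1-en-2-yl)pentanoic acid | C=C(C)[C@H](CC(=O)O)CCO
F5 | step 8 | [6-methyl-1-oxo-1-(prop-2-en-1-yloxy)hept-5-en-2-yl]triphenylphosphonium bromide | C=CCOC(=O)C(CCC=C(C)C)[P+](c1ccccc1)(c1ccccc1)c1ccccc1.[Br-]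
F6 | step 8 | prop-2-en-1-yl 6-methyl-2-(triphenyl-λ5-phosphanylidene)hept-5-enoate | C=CCOC(=O)C(CCC=C(C)C)=P(c1ccccc1)(c1ccccc1)c1ccccc1
F7 | step 9 | prop-2-en-1-yl (2E,6E,9S)-9-[3-(dimethoxyphosphoryl)-4-methoxy-4-oxobutyl]-6,10-dimethyl-2-(4-methylpent-3-en-1-yl)undeca-2,6,10-trienoate | C=C(C)[C@H](C/C=C(\C)CC/C=C(\CCC=C(C)C)C(=O)OCC=C)CCC(C(=O)OC)P(=O)(OC)OC
F8 | step 9 | prop-2-en-1-yl (2E,6E,9S)-9-{3-[bis(trimethylsilyloxy)phosphoryl]-4-methoxy-4-oxobutyl}-6,10-dimethyl-2-(4-methylpent-3-en-1-yl)undeca-2,6,10-trienoate | C=C(C)[C@H](C/C=C(\C)CC/C=C(\CCC=C(C)C)C(=O)OCC=C)CCC(C(=O)OC)P(=O)(O[Si](C)(C)C)O[Si](C)(C)C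
F9 | step 9 | prop-2-en-1-yl (2E,6E,9S)-9-[3-(dichlorophosphoryl)-4-methoxy-4-oxobutyl]-6,10-dimethyl-2-(4-methylpent-3-en-1-yl)undeca-2,6,10-trienoate | C=C(C)[C@H](C/C=C(\C)CC/C=C(\CCC=C(C)C)C(=O)OCC=C)CCC(C(=O)OC)P(=O)(Cl)Cl
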